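The route disconnects the butenolide ring (O1, C2–C5) at O1–C5 together with the exocyclic C6–C7 bond. The (5E)-ylidene, with C7 trans to O1 across C5=C6, is the imprint of an anti oxypalladation of a terminal C5≡C6 alkyne, and C7–C9 with the C7 methyl is a but-2-enal unit joined through its β-carbon. One palladium-catalysed operation therefore closes the lactone, fixes the C5=C6 geometry, forms C6–C7 and sets the C7 stereocentre from (2E)-3-methoxy-2-methylpent-2-en-4-ynoic acid, whose alkene holds carboxyl and alkyne cis, and (E)-but-2-enal. Methylenation, hydroboration and B-alkyl Suzuki coupling with a C11–C18 dienyl iodide, then O-demethylation, complete the target.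

Key step: step 5

Assumption: the sense of induction of the pyridine–oxazoline ligand in step 5 cannot be predicted, so the ligand enantiomer written there stands for whichever enantiomer delivers (3S)-10.

Step 1
Reactants: 1 3-(trimethylsilyl)prop-2-ynoic acid
Product: 2 3-(trimethylsilyl)prop-2-ynoyl chloride
Conditions: (COCl)2 (1.2 equiv), DMF (cat.), CH2Cl2, 0 °C → rt; volatiles removed, used crude
Reagents that add atoms: oxalyl chloride, ClC(=O)C(=O)Cl
Why: Acid chloride formation through the chloroiminium species is routine for silyl-capped propynoic acids, the silyl group shielding the alkyne terminus from HCl addition.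

Step 2
Reactants: 2 3-(trimethylsilyl)prop-2-ynoyl chloride; 3 methyl propanoate
Product: 5 methyl 2-methyl-3-oxo-5-(trimethylsilyl)pent-4-ynoate, via lithium enolate of methyl propanoate 4 (not isolated)
Conditions: LiN(iPr)2 (2.1 equiv), 3 (2.1 equiv), THF, −78 °C; then 2 (1.0 equiv), −78 °C; AcOH quench at −78 °C
Reagents that add atoms: none
Why: Crossed Claisen acylation of a preformed ester enolate by an acid chloride is fast at the acyl carbon, and the second equivalent of enolate converts the β-keto ester into its own enolate, which shields the ynone from conjugate addition; the C2 centre is racemic and is erased in step 3.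

Step 3
Reactants: 5 methyl 2-methyl-3-oxo-5-(trimethylsilyl)pent-4-ynoate
Product: 6 methyl (2E)-3-methoxy-2-methyl-5-(trimethylsilyl)pent-2-en-4-ynoate
Conditions: KN(SiMe3)2 (1.05 equiv), 18-crown-6 (1.1 equiv), THF, −78 °C; then MeOTf (1.2 equiv), −78 → −20 °C
Reagents that add atoms: methyl trifluoromethanesulfonate, COS(=O)(=O)C(F)(F)F
Why: O-alkylation of a non-chelated potassium enolate by a hard electrophile should dominate over C-alkylation, and the crown-complexed enolate prefers the extended W shape with the enolate oxygen anti to the ester, so that the enol ether should form as the 2E isomer with the slim alkynyl group cis to the ester.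

Step 4
Reactants: 6 methyl (2E)-3-methoxy-2-methyl-5-(trimethylsilyl)pent-2-en-4-ynoate
Product: 8 (2E)-3-methoxy-2-methylpent-2-en-4-ynoic acid, via desilylated methyl ester 7 (not isolated)
Conditions: LiOH·H2O (4 equiv), THF/MeOH/H2O, 0 °C → rt; then 1 M HCl to pH 3 at 0 °C, used promptly
Reagents that add atoms: lithium hydroxide, [Li+].[OH-]
Why: Hydroxide-induced protodesilylation of the alkynylsilane is followed in the same pot by saponification of the vinylogous carbonate ester, the tetrasubstituted alkene having no pathway for geometric isomerisation under these conditions.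

Step 5
Reactants: 8 (2E)-3-methoxy-2-methylpent-2-en-4-ynoic acid; 9 (2E)-but-2-enal
Product: 10 (3S)-4-[(2E)-3-methoxy-4-methyl-5-oxofuran-2(5H)-ylidene]-3-methylbutanal
Conditions: Pd(OAc)2 (5 mol %), (S)-4-tert-butyl-2-(pyridin-2-yl)-4,5-dihydro-1,3-oxazole (6 mol %), HBF4·OEt2 (10 mol %), 9 (3 equiv), ClCH2CH2Cl, 25–40 °C, slow addition of 8
Reagents that add atoms: none
Why: Proposed new method: a cationic divalent-palladium centre carrying the chiral pyridine–oxazoline ligand should bind the terminal alkyne of 8, the cis-held carboxyl oxygen should attack C5 from the face opposite the metal (5-exo-dig closure of the lactone ring O1–C2–C3–C4–C5) so that palladium sits on C6 trans to O1, the alkenylpalladium should insert the enal in syn fashion with C6 bonding to the β-carbon, and protonolysis of the palladium enolate by the proton released in the cyclisation should free 10 and the catalyst without a change of oxidation state. The closest known reaction type is the divalent-palladium-catalysed oxypalladation of alkynoic acids followed by conjugate addition to acrolein or vinyl ketones and protonolysis, together with enantioselective conjugate additions of organopalladium species to β-substituted enones under pyridine–oxazoline ligation; insertion of a β-substituted enal with creation of a stereocentre is the unproven extension. The E geometry of C5=C6 follows from anti oxypalladation and retention at C6, and the 5-exo mode is favoured because the 2E alkene holds the carboxyl oxygen next to the internal alkyne carbon, which is also the carbon a coordinated terminal alkyne offers to a nucleophile. The C7 stereocentre is set by the chiral ligand on palladium, which must distinguish the two faces of the enal in the insertion step. The step needs insertion to outrun protodepalladation of the alkenylpalladium (excess enal, weakly coordinating BF4 counter-ion) and protonolysis to outrun β-hydride elimination (bidentate nitrogen ligand, acidic medium); any Z isomer of 8 cannot cyclise and is left behind.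

Step 6
Reactants: 10 (3S)-4-[(2E)-3-methoxy-4-methyl-5-oxofuran-2(5H)-ylidene]-3-methylbutanal
Product: 11 (5E)-4-methoxy-3-methyl-5-[(2S)-2-methylpent-4-en-1-ylidene]furan-2(5H)-one
Conditions: Ph3PCH3Br (1.2 equiv), KN(SiMe3)2 (1.1 equiv), THF, 0 °C; then 10, −78 → 0 °C, cold NH4Cl quench
Reagents that add atoms: methylenetriphenylphosphorane, C=P(c1ccccc1)(c1ccccc1)c1ccccc1 (made in the flask from methyltriphenylphosphonium bromide, C[P+](c1ccccc1)(c1ccccc1)c1ccccc1.[Br-])
Why: Wittig methylenation of an unhindered aldehyde is fast at low temperature, the lactone carbonyl (a vinylogous carbonate) is inert to the ylide, and the small excess of ylide with a cold quench keeps the moderately acidic H–C7 of the dienyl lactone, and hence the C7 configuration and the C5=C6 geometry, away from prolonged base.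

Step 7
Reactants: 12 3-bromofuran; 13 (5-chloropent-1-yn-1-yl)trimethylsilane
Product: 15 3-[5-(trimethylsilyl)pent-4-yn-1-yl]furan, via alkylmagnesium chloride 14 (not isolated)
Conditions: 13, Mg, THF, reflux; then 12, NiCl2(dppp) (3 mol %), THF, 0 °C → rt
Reagents that add atoms: none
Why: Nickel-catalysed Kumada coupling of primary alkyl Grignard reagents with 3-bromofuran is an established entry to 3-alkylfurans, and the silyl cap removes the acidic alkyne hydrogen.

Step 8
Reactants: 15 3-[5-(trimethylsilyl)pent-4-yn-1-yl]furan
Product: 16 3-(pent-4-yn-1-yl)furan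
Conditions: K2CO3 (0.2 equiv), MeOH, rt
Reagents that add atoms: none
Why: Base-catalysed methanolysis of the alkynyl–silicon bond (protodesilylation) is selective and leaves the furan untouched.

Step 9
Reactants: 16 3-(pent-4-yn-1-yl)furan
Product: 18 (2E)-6-(furan-3-yl)-3-methylhex-2-en-1-ol, via alkenyldimethylalane 17 (not isolated)
Conditions: Me3Al (2.5 equiv), Cp2ZrCl2 (0.25 equiv), CH2Cl2, 0 °C → rt; then (CH2O)n, 0 °C → rt; aq. potassium sodium tartrate
Reagents that add atoms: trimethylaluminium, C[Al](C)C; formaldehyde (from paraformaldehyde), C=O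
Why: Zirconium-catalysed carboalumination (Negishi carboalumination) adds methyl and aluminium syn across the terminal alkyne with methyl on the internal carbon, which fixes the E geometry of C14=C15, and the alkenylalane then adds to formaldehyde with retention.

Step 10
Reactants: 18 (2E)-6-(furan-3-yl)-3-methylhex-2-en-1-ol
Product: 19 3-[(4E)-6-bromo-4-methylhex-4-en-1-yl]furan
Conditions: CBr4 (1.3 equiv), PPh3 (1.4 equiv), CH2Cl2, −20 → 0 °C; used without storage
Reagents that add atoms: tetrabromomethane, BrC(Br)(Br)Br
Why: The Appel reaction converts a primary allylic alcohol into the bromide under near-neutral conditions that the furan tolerates, without allylic transposition or loss of alkene geometry.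

Step 11
Reactants: 19 3-[(4E)-6-bromo-4-methylhex-4-en-1-yl]furan; 20 prop-1-yn-1-ylmagnesium bromide
Product: 21 3-[(4E)-4-methylnon-4-en-7-yn-1-yl]furan
Conditions: 20 (1.5 equiv), CuBr·SMe2 (10 mol %), THF, 0 °C → rt
Reagents that add atoms: none
Why: Copper-catalysed coupling of an alkynyl Grignard reagent with a primary allylic bromide gives the skipped enyne by direct substitution at the unhindered CH2 (the γ-carbon is fully substituted) with retention of the E alkene.

Step 12
Reactants: 21 3-[(4E)-4-methylnon-4-en-7-yn-1-yl]furan
Product: 23 3-[(4E,7E)-8-iodo-4-methylnona-4,7-dien-1-yl]furan, via alkenylzirconocene chloride 22 (not isolated)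
Conditions: Cp2Zr(H)Cl (2 equiv), THF, rt → 50 °C, dark; then iodine, THF, 0 °C; aq. Na2S2O3
Reagents that add atoms: iodine, [I][I]
Why: Hydrozirconation with excess Cp2Zr(H)Cl under equilibrating conditions places zirconium by syn addition on the less hindered, methyl-bearing alkyne carbon, and iodinolysis with retention gives the E 2-iodoalkene, the trisubstituted alkene and the furan being inert to the hydride.

Step 13
Reactants: 11 (5E)-4-methoxy-3-methyl-5-[(2S)-2-methylpent-4-en-1-ylidene]furan-2(5H)-one; 23 3-[(4E,7E)-8-iodo-4-methylnona-4,7-dien-1-yl]furan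
Product: 25 (5E)-5-[(2S,6E,9E)-13-(furan-3-yl)-2,6,10-trimethyltrideca-6,9-dien-1-ylidene]-4-methoxy-3-methylfuran-2(5H)-one, via B-alkyl-9-BBN adduct 24 (not isolated)
Conditions: 11, 9-BBN (1.3 equiv), THF, 0 °C → rt; then 23 (1.1 equiv), PdCl2(dppf)·CH2Cl2 (5 mol %), AsPh3 (10 mol %), Cs2CO3 (2 equiv), DMF/THF/H2O, rt, dark
Reagents that add atoms: none
Why: 9-BBN hydroborates only the monosubstituted terminal alkene at its terminus, and the B-alkyl Suzuki–Miyaura coupling forms C10–C11 with retention of the iodide geometry under mild base, both events being remote from C7.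

Step 14
Reactants: 25 (5E)-5-[(2S,6E,9E)-13-(furan-3-yl)-2,6,10-trimethyltrideca-6,9-dien-1-ylidene]-4-methoxy-3-methylfuran-2(5H)-one
Product: 26 (5E)-5-[(2S,6E,9E)-13-(furan-3-yl)-2,6,10-trimethyltrideca-6,9-dien-1-ylidene]-4-hydroxy-3-methylfuran-2(5H)-one
Conditions: LiCl (10 equiv), DMSO, 80 °C, argon, dark; then 1 M HCl to pH 3 at 0 °C
Reagents that add atoms: none
Why: Nucleophilic O-demethylation of a methyl tetronate by chloride in a dipolar aprotic solvent (substitution at the methyl carbon with the tetronate, a vinylogous carboxylate, as leaving group) should leave the alkenes, the furan and C7 untouched.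

Compound list
1 | 3-(trimethylsilyl)prop-2-ynoic acid | C[Si](C)(C)C#CC(=O)O | starting material
2 | 3-(trimethylsilyl)prop-2-ynoyl chloride | C[Si](C)(C)C#CC(=O)Cl | intermediate
3 | methyl propanoate | CCC(=O)OC | starting material
4 | lithium enolate of methyl propanoate (geometry immaterial) | [Li+].CC=C([O-])OC | intermediate (not isolated)
5 | methyl 2-methyl-3-oxo-5-(trimethylsilyl)pent-4-ynoate (racemic) | COC(=O)C(C)C(=O)C#C[Si](C)(C)C | intermediate
6 | methyl (2E)-3-methoxy-2-methyl-5-(trimethylsilyl)pent-2-en-4-ynoate | C[Si](C)(C)C#C/C(OC)=C(/C)C(=O)OC | intermediate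
7 | methyl (2E)-3-methoxy-2-methylpent-2-en-4-ynoate | C#C/C(OC)=C(/C)C(=O)OC | intermediate (not isolated)
8 | (2E)-3-methoxy-2-methylpent-2-en-4-ynoic acid | C#C/C(OC)=C(/C)C(=O)O | intermediate
9 | (2E)-but-2-enal | C/C=C/C=O | starting material
10 | (3S)-4-[(2E)-3-methoxy-4-methyl-5-oxofuran-2(5H)-ylidene]-3-methylbutanal | CC1=C(OC)/C(=C\[C@@H](C)CC=O)OC1=O | intermediate
11 | (5E)-4-methoxy-3-methyl-5-[(2S)-2-methylpent-4-en-1-ylidene]furan-2(5H)-one | CC1=C(OC)/C(=C\[C@@H](C)CC=C)OC1=O | intermediate
12 | 3-bromofuran | Brc1ccoc1 | starting material
13 | (5-chloropent-1-yn-1-yl)trimethylsilane | C[Si](C)(C)C#CCCCCl | starting material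
14 | [5-(trimethylsilyl)pent-4-yn-1-yl]magnesium chloride | C[Si](C)(C)C#CCCC[Mg]Cl | intermediate (not isolated)
15 | 3-[5-(trimethylsilyl)pent-4-yn-1-yl]furan | C[Si](C)(C)C#CCCCc1ccoc1 | intermediate
16 | 3-(pent-4-yn-1-yl)furan | C#CCCCc1ccoc1 | intermediate
17 | [(1E)-5-(furan-3-yl)-2-methylpent-1-en-1-yl]dimethylalumane | C[Al](C)/C=C(\C)CCCc1ccoc1 | intermediate (not isolated)
18 | (2E)-6-(furan-3-yl)-3-methylhex-2-en-1-ol | OC/C=C(\C)CCCc1ccoc1 | intermediate
19 | 3-[(4E)-6-bromo-4-methylhex-4-en-1-yl]furan | BrC/C=C(\C)CCCc1ccoc1 | intermediate
20 | prop-1-yn-1-ylmagnesium bromide | CC#C[Mg]Br | starting material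
21 | 3-[(4E)-4-methylnon-4-en-7-yn-1-yl]furan | CC#CC/C=C(\C)CCCc1ccoc1 | intermediate
22 | chlorobis(cyclopentadienyl)[(2E,5E)-9-(furan-3-yl)-6-methylnona-2,5-dien-2-yl]zirconium | C/C(=C\C/C=C(\C)CCCc1ccoc1)[Zr](Cl)(C1C=CC=C1)C1C=CC=C1 | intermediate (not isolated)
23 | 3-[(4E,7E)-8-iodo-4-methylnona-4,7-dien-1-yl]furan | C/C(I)=C\C/C=C(\C)CCCc1ccoc1 | intermediate
24 | (5E)-5-[(2S)-5-(9-borabicyclo[3.3.1]nonan-9-yl)-2-methylpentylidene]-4-methoxy-3-methylfuran-2(5H)-one | CC1=C(OC)/C(=C\[C@@H](C)CCCB2C3CCCC2CCC3)OC1=O | intermediate (not isolated)
25 | (5E)-5-[(2S,6E,9E)-13-(furan-3-yl)-2,6,10-trimethyltrideca-6,9-dien-1-ylidene]-4-methoxy-3-methylfuran-2(5H)-one | CC1=C(OC)/C(=C\[C@@H](C)CCC/C(C)=C/C/C=C(\C)CCCc2ccoc2)OC1=O | intermediate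
26 | (5E)-5-[(2S,6E,9E)-13-(furan-3-yl)-2,6,10-trimethyltrideca-6,9-dien-1-ylidene]-4-hydroxy-3-methylfuran-2(5H)-one | CC1=C(O)/C(=C\[C@@H](C)CCC/C(C)=C/C/C=C(\C)CCCc2ccoc2)OC1=O | target

Total step count: 14. Longest linear sequence: 8 steps (steps 1–6, 13 and 14; the branch through steps 7–12, 13 and 14 is equally long).

Steps most likely to fail

Step 5. The alkenylpalladium intermediate may be protonated before the enal inserts (plain cycloisomerisation to the 5-methylene lactone), β-hydride elimination may follow insertion, or the ligand may discriminate poorly between the enal faces. The fallback uses known chemistry and sets out from 8. Iodolactonisation (iodine, NaHCO3, MeCN, 0 °C, dark) adds oxygen and iodine anti across the alkyne in the 5-exo mode and should give (5E)-5-(iodomethylidene)-4-methoxy-3-methylfuran-2(5H)-one F1, with iodine trans to O1. An enantioselective redox-relay Heck reaction of F1 with (E)-but-2-en-1-ol then follows (zerovalent palladium source Pd2(dba)3, chiral pyridine–oxazoline ligand, Ag2CO3 as base and iodide scavenger, DMA, rt). This reaction type is established for alkenyl triflates and acyclic alkenols, and the silver salt brings the iodide onto the same cationic pathway. The alkenyl group is transferred with retention to the alkene carbon remote from the hydroxyl, and chain walking to the carbinol carbon releases the aldehyde, so the route is rejoined at 10.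

Step 3. Alkylation may occur at carbon instead of oxygen, or through a chelated enolate that places the methoxy group syn to the ester (Z), an isomer that cannot lactonise. The fallback sets out from 5 and replaces kinetic enolate alkylation by addition–elimination under thermodynamic control. Ph3PCl2 and Et3N in CH2Cl2 convert 5 into the vinylogous acid chloride methyl 3-chloro-2-methyl-5-(trimethylsilyl)pent-2-en-4-ynoate F2 (either geometry). NaOMe in MeOH (0 °C → rt) then replaces chloride at C3 by methoxide; because methoxide exchange at C3 is reversible, the more stable E isomer with the methoxy group anti to the ester should accumulate. The same reagent removes the silyl group, so the route is rejoined at 7, which is saponified as in step 4.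

Step 14. Dealkylation may be too slow at temperatures the molecule tolerates, so that forcing conditions equilibrate the E-ylidene toward Z or degrade the furan and the skipped diene. The fallback moves the dealkylation ahead of the fragment coupling and sets out from 11. LiCl in DMSO, applied to this small and robust intermediate where harsher conditions and separation of geometric isomers are affordable, should give (5E)-4-hydroxy-3-methyl-5-[(2S)-2-methylpent-4-en-1-ylidene]furan-2(5H)-one F3. Hydroboration with 2.3 equiv of 9-BBN, one equivalent being consumed by the acidic hydroxyl, should give (5E)-4-[(9-borabicyclo[3.3.1]nonan-9-yl)oxy]-5-[(2S)-5-(9-borabicyclo[3.3.1]nonan-9-yl)-2-methylpentylidene]-3-methylfuran-2(5H)-one F4. Suzuki coupling of F4 with 23 under the conditions of step 13 with one further equivalent of Cs2CO3, then acidification to pH 3, rejoins the route at 26.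

Further compounds
F1 | step 5 | (5E)-5-(iodomethylidene)-4-methoxy-3-methylfuran-2(5H)-one | CC1=C(OC)/C(=C\I)OC1=O
F2 | step 3 | methyl 3-chloro-2-methyl-5-(trimethylsilyl)pent-2-en-4-ynoate (either geometry) | COC(=O)C(C)=C(Cl)C#C[Si](C)(C)C
F3 | step 14 | (5E)-4-hydroxy-3-methyl-5-[(2S)-2-methylpent-4-en-1-ylidene]furan-2(5H)-one | CC1=C(O)/C(=C\[C@@H](C)CC=C)OC1=O
F4 | step 14 | (5E)-4-[(9-borabicyclo[3.3.1]nonan-9-yl)oxy]-5-[(2S)-5-(9-borabicyclo[3.3.1]nonan-9-yl)-2-methylpentylidene]-3-methylfuran-2(5H)-one | CC1=C(OB2C3CCCC2CCC3)/C(=C\[C@@H](C)CCCB2C3CCCC2CCC3)OC1=O
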